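**Retrosynthetic overview**

1. Last disconnections: the coumarin ether (Mitsunobu) and the side-chain sp3–sp2 bond next to the trisubstituted alkene (B-alkyl Suzuki–Miyaura). They lead back to (3R)-3-ethenyl-2,2-dimethyl-4-methylidenecyclohexan-1-one, an (E)-C4 enol triflate and 4-hydroxy-5-methylcoumarin.
2. Key disconnection: the cyclohexanone (C1 = carbonyl carbon) is cut at C2–C3 and at C5–C6 into the enolate of 3-methylbutan-2-one (C6–C1–C2) and a 2-methylidenepropane-1,3-diyl unit (C3–C4(=CH2)–C5) carried by a dienyl biscarbonate. Both bonds form in one flask, first under iridium and then under palladium catalysis, as a (3+3) annulation.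
3. Enabling feature: C4 bears the exocyclic methylene, so C3 and C5 are the two allylic carbons of one 2-substituted allyl unit, and each faces an α-carbon of the C1 ketone (quaternary C2, methylene C6). The C3 side chain begins with CH2–CH2, so it can enter as the vinyl group that a branched-selective allylic substitution leaves behind.
4. Ring order: the carbocycle in step 4, where the chiral iridium catalyst also sets the C3 stereocentre; the pyranone ring of the coumarin by lactonisation in step 9; the benzene ring is bought.

Key step: step 4

Assumption: the ligand written as (Ra,R,R) in step 4 stands for the enantiomer of this phosphoramidite that delivers the enolate to the Re face of the substituted allyl terminus (the sense that gives 3R). If the facial rule of this ligand family points the other way for this substrate, its mirror image is used. Compounds 4 and 15 are taken as purchasable.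

**Route**

Step 1
Reactants: 1 3-bromo-3-methylbutan-2-one
Product: 2 trimethyl[(3-methylbut-2-en-2-yl)oxy]silane
Conditions: Zn dust, Me3SiCl, TMEDA, Et2O, 0 °C → rt
Reagents that add atoms: chlorotrimethylsilane, C[Si](C)(C)Cl
Why: Reductive silylation of an α-bromo ketone (Reformatsky-type zinc enolate trapped on oxygen) places the enol ether double bond at the carbon that carried bromine, so the tetrasubstituted enol silane should form free of its terminal regioisomer.

Step 2
Reactants: 3 2-bromoprop-2-en-1-ol; 4 (2E)-3-(tributylstannyl)prop-2-en-1-ol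
Product: 5 (2E)-4-methylidenepent-2-ene-1,5-diol
Conditions: Pd(PPh3)4 (5 mol %), CuI (10 mol %), DMF, 60 °C
Reagents that add atoms: none
Why: Stille coupling of a vinyl bromide with an (E)-vinylstannane tolerates free hydroxyl groups and proceeds with retention of the alkene geometry, which should give the 2-substituted (E)-diene.

Step 3
Reactants: 5 (2E)-4-methylidenepent-2-ene-1,5-diol
Product: 6 dimethyl (2E)-4-methylidenepent-2-ene-1,5-diyl biscarbonate
Conditions: ClCO2Me (2.5 equiv), pyridine, DMAP (cat.), CH2Cl2, 0 °C → rt
Reagents that add atoms: methyl chloroformate, COC(=O)Cl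
Why: Acylation of both primary allylic alcohols (carbonate formation) installs the two leaving groups, which differ only in the kind of allyl unit they sit on.

Step 4
Reactants: 6 dimethyl (2E)-4-methylidenepent-2-ene-1,5-diyl biscarbonate; 2 trimethyl[(3-methylbut-2-en-2-yl)oxy]silane
Product: 9 (3R)-3-ethenyl-2,2-dimethyl-4-methylidenecyclohexan-1-one, via acyclic ketone carbonate 7 (not isolated), via lithium enolate 8 (not isolated)
Conditions: one flask; stage 1: [Ir(cod)Cl]2 (2 mol %), (Ra,R,R)-O,O′-(1,1′-binaphthalene-2,2′-diyl)-N,N-bis(1-phenylethyl)phosphoramidite (4 mol %, pre-activated with n-PrNH2), CsF (0.4 equiv), ZnF2 (0.5 equiv), 2 (1.3 equiv), DME, 50 °C; stage 2: THF, −78 °C, LiN(SiMe3)2 (1.6 equiv), then Pd(PPh3)4 (5 mol %), −78 °C → rt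
Reagents that add atoms: none
Why: Stage 1 is an iridium-catalysed asymmetric allylic alkylation, whose closest precedents are fluoride-activated ketone enol silanes with allylic carbonates and dienyl carbonates with stabilised carbanions: the cyclometalated iridium phosphoramidite ionises only the dienyl carbonate of 6 (the other carbonate sits on a 2-substituted allyl unit, which this catalyst class ionises very slowly), and the fluoride-released tetrasubstituted enolate of 2 attacks the substituted allyl terminus anti to iridium, which forms the C2–C3 bond between the quaternary carbon and the new stereocentre and leaves the vinyl group. Stage 2 is an intramolecular Tsuji–Trost alkylation: LiN(SiMe3)2 can enolise 7 only toward its methyl group because the other α-carbon is now quaternary, zerovalent palladium ionises the remaining carbonate to a 2-substituted π-allyl complex whose two CH2 termini are constitutionally equivalent, and C-attack of enolate 8 on either terminus closes the cyclohexanone in a 6-(enolendo)-exo mode, which forms C5–C6 and leaves the other CH2 as the exocyclic methylene. The only new stereocentre, C3, is set in stage 1 by the chiral ligand (catalyst control, Re-face attack gives R); it is not α to the ketone and should not epimerise in stage 2. The selectivities needed are branched over linear attack in stage 1, which is the intrinsic preference of iridium allyl complexes for the substituted terminus (C3 is the substituted terminus of either η3 isomer of the dienyl complex), and C- over O-allylation in stage 2, which is secured because an O-allylated enol ether would be re-ionised by zerovalent palladium and funnelled to the C–C product; the ring closure itself has no regiochemical issue because of the equivalence of the π-allyl termini.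

Step 5
Reactants: 9 (3R)-3-ethenyl-2,2-dimethyl-4-methylidenecyclohexan-1-one
Product: 10 (3R)-2,2-dimethyl-4-methylidene-3-[2-(4,4,5,5-tetramethyl-1,3,2-dioxaborolan-2-yl)ethyl]cyclohexan-1-one
Conditions: [Ir(cod)Cl]2 (1.5 mol %), Ph2PCH2PPh2 (3 mol %), pinacolborane (1.2 equiv), CH2Cl2, rt
Reagents that add atoms: pinacolborane, CC1(C)OBOC1(C)C
Why: Iridium-catalysed anti-Markovnikov hydroboration with pinacolborane is strongly sterically discriminating, so the monosubstituted vinyl group should react ahead of the 1,1-disubstituted exocyclic alkene and the hindered ketone (9-BBN is avoided because it reacts about as fast with 1,1-disubstituted alkenes), and the stereocentre is not touched.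

Step 6
Reactants: 11 ethyl 3-oxobutanoate
Product: 12 ethyl (2E)-3-{[(trifluoromethyl)sulfonyl]oxy}but-2-enoate
Conditions: Tf2O, aq. Me4NOH, hexanes, 5–10 °C
Reagents that add atoms: trifluoromethanesulfonic anhydride, O=S(=O)(OS(=O)(=O)C(F)(F)F)C(F)(F)F
Why: O-Triflation of the β-keto ester enolate with a non-chelating tetramethylammonium counter-ion should favour the (E)-enol triflate, in which the triflate is trans to the ester.

Step 7
Reactants: 12 ethyl (2E)-3-{[(trifluoromethyl)sulfonyl]oxy}but-2-enoate
Product: 13 (2E)-4-hydroxybut-2-en-2-yl trifluoromethanesulfonate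
Conditions: iBu2AlH (2.2 equiv), CH2Cl2, −78 °C; aq. potassium sodium tartrate
Reagents that add atoms: none
Why: 1,2-Reduction of the enoate by the aluminium hydride at low temperature should give the allylic alcohol and leave the alkenyl triflate and its geometry intact.

Step 8
Reactants: 10 (3R)-2,2-dimethyl-4-methylidene-3-[2-(4,4,5,5-tetramethyl-1,3,2-dioxaborolan-2-yl)ethyl]cyclohexan-1-one; 13 (2E)-4-hydroxybut-2-en-2-yl trifluoromethanesulfonate
Product: 14 (3R)-3-[(3E)-5-hydroxy-3-methylpent-3-en-1-yl]-2,2-dimethyl-4-methylidenecyclohexan-1-one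
Conditions: Pd(OAc)2 (5 mol %), RuPhos (10 mol %), K3PO4 (3 equiv), toluene/H2O 10:1, 80 °C
Reagents that add atoms: none
Why: B-alkyl Suzuki–Miyaura coupling of a primary alkylboronate with an alkenyl triflate proceeds with retention of the alkene geometry, so the (E)-trisubstituted alkene should result; the ketone, the exocyclic alkene, the free alcohol and the remote stereocentre are not involved.

Step 9
Reactants: 15 1-(2-hydroxy-6-methylphenyl)ethan-1-one; 16 diethyl carbonate
Product: 17 4-hydroxy-5-methyl-2H-chromen-2-one
Conditions: NaH (3 equiv), toluene, 110 °C; then aq. HCl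
Reagents that add atoms: none
Why: Claisen-type C-acylation of the ketone enolate by diethyl carbonate followed by lactonisation onto the phenol is the standard 4-hydroxycoumarin synthesis, and the methyl group ortho to the acetyl group ends at C5.

Step 10
Reactants: 14 (3R)-3-[(3E)-5-hydroxy-3-methylpent-3-en-1-yl]-2,2-dimethyl-4-methylidenecyclohexan-1-one; 17 4-hydroxy-5-methyl-2H-chromen-2-one
Product: 18 4-{[(2E)-5-[(1R)-2,2-dimethyl-6-methylidene-3-oxocyclohexyl]-3-methylpent-2-en-1-yl]oxy}-5-methyl-2H-chromen-2-one
Conditions: PPh3, diisopropyl azodicarboxylate, THF, 0 °C → rt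
Reagents that add atoms: none
Why: Mitsunobu O-alkylation of the acidic 4-hydroxycoumarin by the primary allylic alcohol (SN2 at CH2, no allylic transposition expected) runs under neutral conditions, which should preserve the ketone, both alkenes and the stereocentre.

**Compound list**

1 | 3-bromo-3-methylbutan-2-one | CC(=O)C(C)(C)Br | starting material
2 | trimethyl[(3-methylbut-2-en-2-yl)oxy]silane | CC(=C(C)C)O[Si](C)(C)C | intermediate
3 | 2-bromoprop-2-en-1-ol | OCC(Br)=C | starting material
4 | (2E)-3-(tributylstannyl)prop-2-en-1-ol | CCCC[Sn](CCCC)(CCCC)/C=C/CO | starting material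
5 | (2E)-4-methylidenepent-2-ene-1,5-diol | OC/C=C/C(=C)CO | intermediate
6 | dimethyl (2E)-4-methylidenepent-2-ene-1,5-diyl biscarbonate | COC(=O)OC/C=C/C(=C)COC(=O)OC | intermediate
7 | (3R)-3-ethenyl-4,4-dimethyl-2-methylidene-5-oxohexyl methyl carbonate | CC(=O)C(C)(C)[C@@H](C(=C)COC(=O)OC)C=C | intermediate (not isolated)
8 | lithium (4R)-4-ethenyl-5-{[(methoxycarbonyl)oxy]methyl}-3,3-dimethylhexa-1,5-dien-2-olate | [Li+].[O-]C(=C)C(C)(C)[C@@H](C(=C)COC(=O)OC)C=C | intermediate (not isolated)
9 | (3R)-3-ethenyl-2,2-dimethyl-4-methylidenecyclohexan-1-one | C=C1CCC(=O)C(C)(C)[C@@H]1C=C | intermediate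
10 | (3R)-2,2-dimethyl-4-methylidene-3-[2-(4,4,5,5-tetramethyl-1,3,2-dioxaborolan-2-yl)ethyl]cyclohexan-1-one | C=C1CCC(=O)C(C)(C)[C@@H]1CCB2OC(C)(C)C(C)(C)O2 | intermediate
11 | ethyl 3-oxobutanoate | CCOC(=O)CC(C)=O | starting material
12 | ethyl (2E)-3-{[(trifluoromethyl)sulfonyl]oxy}but-2-enoate | CCOC(=O)/C=C(\C)OS(=O)(=O)C(F)(F)F | intermediate
13 | (2E)-4-hydroxybut-2-en-2-yl trifluoromethanesulfonate | OC/C=C(\C)OS(=O)(=O)C(F)(F)F | intermediate
14 | (3R)-3-[(3E)-5-hydroxy-3-methylpent-3-en-1-yl]-2,2-dimethyl-4-methylidenecyclohexan-1-one | C=C1CCC(=O)C(C)(C)[C@@H]1CC/C(C)=C/CO | intermediate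
15 | 1-(2-hydroxy-6-methylphenyl)ethan-1-one | CC(=O)c1c(C)cccc1O | starting material
16 | diethyl carbonate | CCOC(=O)OCC | starting material
17 | 4-hydroxy-5-methyl-2H-chromen-2-one | Cc1cccc2oc(=O)cc(O)c12 | intermediate
18 | 4-{[(2E)-5-[(1R)-2,2-dimethyl-6-methylidene-3-oxocyclohexyl]-3-methylpent-2-en-1-yl]oxy}-5-methyl-2H-chromen-2-one | C=C1CCC(=O)C(C)(C)[C@@H]1CC/C(C)=C/COc1cc(=O)oc2cccc(C)c12 | target

**Step count**

Total: 10 steps. Longest linear sequence: 6 steps (steps 2, 3, 4, 5, 8, 10).

**Steps most likely to fail**

Step 4. The fluoride-released tetrasubstituted enolate may add too slowly to the crowded dienyl iridium complex, so that protodesilylation to the parent ketone, attack at an unsubstituted terminus or double allylation take over; in stage 2, O-allylation could compete. The fallback builds the quaternary carbon–stereocentre bond with the more nucleophilic isobutyrate silyl ketene acetal, a documented nucleophile class for this catalysis, and makes the ketone afterwards. It sets out from 3 and comes back to the route at 7. Silylation of 3 (tBuMe2SiCl, imidazole) would give [(2-bromoprop-2-en-1-yl)oxy](tert-butyl)dimethylsilane F1. Stille coupling of F1 with 4 would give (2E)-4-({[tert-butyl(dimethyl)silyl]oxy}methyl)penta-2,4-dien-1-ol F2, and ClCO2Me with pyridine would give (2E)-4-({[tert-butyl(dimethyl)silyl]oxy}methyl)penta-2,4-dien-1-yl methyl carbonate F3. Iridium-catalysed allylic alkylation of F3 with 1-methoxy-2-methyl-1-(trimethylsilyloxy)prop-1-ene and the same ligand would give methyl (3R)-4-({[tert-butyl(dimethyl)silyl]oxy}methyl)-3-ethenyl-2,2-dimethylpent-4-enoate F4. Me3SiCH2Li followed by methanol would turn the ester into the methyl ketone (4R)-5-({[tert-butyl(dimethyl)silyl]oxy}methyl)-4-ethenyl-3,3-dimethylhex-5-en-2-one F5. Bu4NF would free (4R)-4-ethenyl-5-(hydroxymethyl)-3,3-dimethylhex-5-en-2-one F6, and ClCO2Me with pyridine would give 7, which is then closed to 9 under the stage 2 conditions of step 4.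

Step 5. Chemoselectivity may be lost through concurrent hydroboration of the exocyclic methylene, reduction of the ketone, or metal hydride migration of the skipped diene into conjugation, which would erase the stereocentre. The fallback replaces boron by silicon and the Suzuki coupling by a cross-electrophile coupling. It sets out from 9 and comes back to the route at 14, so that step 8 is bypassed as well. Platinum-catalysed hydrosilylation of 9 with diethoxy(methyl)silane and Pt2[(Me2SiCH=CH2)2O]3 (zerovalent platinum), which strongly prefers monosubstituted alkenes, would give (3R)-3-{2-[diethoxy(methyl)silyl]ethyl}-2,2-dimethyl-4-methylidenecyclohexan-1-one F7. Tamao–Fleming oxidation (H2O2, KF, KHCO3) would give (3R)-3-(2-hydroxyethyl)-2,2-dimethyl-4-methylidenecyclohexan-1-one F8, and I2, PPh3 and imidazole would give (3R)-3-(2-iodoethyl)-2,2-dimethyl-4-methylidenecyclohexan-1-one F9. Nickel-catalysed reductive coupling of F9 with 13 (NiBr2(MeOCH2CH2OMe), 4,4′-di-tert-butyl-2,2′-bipyridine, Mn powder, N,N-dimethylacetamide) would give 14.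

Step 10. The ambident 4-hydroxycoumarin may be alkylated at C3 or at the lactone oxygen (giving a 2-alkoxychromone) instead of at O4, a tendency the peri methyl group could increase. The fallback reverses the polarity of the ether formation. It sets out from 17 and comes back to the route at 18. POCl3 with catalytic Et3N would convert 17 into 4-chloro-5-methyl-2H-chromen-2-one F10, and the sodium alkoxide of 14 (NaH, 1.0 equiv, THF, 0 °C) would displace chloride by addition–elimination at C4, which can only give the O4 ether 18.

Further compounds
F1 | step 4 | [(2-bromoprop-2-en-1-yl)oxy](tert-butyl)dimethylsilane | C=C(Br)CO[Si](C)(C)C(C)(C)C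
F2 | step 4 | (2E)-4-({[tert-butyl(dimethyl)silyl]oxy}methyl)penta-2,4-dien-1-ol | OC/C=C/C(=C)CO[Si](C)(C)C(C)(C)C
F3 | step 4 | (2E)-4-({[tert-butyl(dimethyl)silyl]oxy}methyl)penta-2,4-dien-1-yl methyl carbonate | COC(=O)OC/C=C/C(=C)CO[Si](C)(C)C(C)(C)C
F4 | step 4 | methyl (3R)-4-({[tert-butyl(dimethyl)silyl]oxy}methyl)-3-ethenyl-2,2-dimethylpent-4-enoate | COC(=O)C(C)(C)[C@@H](C(=C)CO[Si](C)(C)C(C)(C)C)C=C
F5 | step 4 | (4R)-5-({[tert-butyl(dimethyl)silyl]oxy}methyl)-4-ethenyl-3,3-dimethylhex-5-en-2-one | CC(=O)C(C)(C)[C@@H](C(=C)CO[Si](C)(C)C(C)(C)C)C=C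
F6 | step 4 | (4R)-4-ethenyl-5-(hydroxymethyl)-3,3-dimethylhex-5-en-2-one | CC(=O)C(C)(C)[C@@H](C(=C)CO)C=C
F7 | step 5 | (3R)-3-{2-[diethoxy(methyl)silyl]ethyl}-2,2-dimethyl-4-methylidenecyclohexan-1-one | C=C1CCC(=O)C(C)(C)[C@@H]1CC[Si](C)(OCC)OCC
F8 | step 5 | (3R)-3-(2-hydroxyethyl)-2,2-dimethyl-4-methylidenecyclohexan-1-one | C=C1CCC(=O)C(C)(C)[C@@H]1CCO
F9 | step 5 | (3R)-3-(2-iodoethyl)-2,2-dimethyl-4-methylidenecyclohexan-1-one | C=C1CCC(=O)C(C)(C)[C@@H]1CCI
F10 | step 10 | 4-chloro-5-methyl-2H-chromen-2-one | Cc1cccc2oc(=O)cc(Cl)c12
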